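**Strategy.** The quinone ring (C1 and C4 carbonyls, C2 OH, C3 side chain, C5 OMe, C6 H) is the enol form of a cyclohexane-1,2,4,5-tetraone made of two α-keto acid C3 units joined head to tail: C1–C2–C3 (a 2-oxo ester whose C3 carries the side chain) and C4–C5–C6 (a pyruvate). Everything rests on cutting C3–C4 and C6–C1. The oxygen on side-chain C2′ sits 1,3 to ring C3, so it serves as a temporary tether: in the precursor it is the pyruvate ester oxygen. Base moves the pyruvoyl group from this oxygen to C3 through a five-membered transition state, then closes C6 onto the methyl ester, giving the dihydroxyquinone and freeing the C2′ hydroxyl for acetylation.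

Key step: step 6

Remark: hydroxyquinones are drawn as 1,4-dione tautomers with the ring numbering of the target, and each stereodescriptor is the CIP descriptor of the compound as drawn (for 7 it reads S for the same spatial arrangement).

**Step 1**
Reactants: 1 (R)-epichlorohydrin; 2 decylmagnesium bromide
Product: 3 (2R)-1-chlorotridecan-2-ol
Conditions: CuI (10 mol %), THF, −40 to −20 °C; then 1 M HCl
Reagents that add atoms: none
Why: Copper-catalysed Grignard opening of the epoxide (SN2 at the unsubstituted ring CH2, faster than displacement of chloride) should give the chlorohydrin with the stereocentre of 1 untouched.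

**Step 2**
Reactants: 3 (2R)-1-chlorotridecan-2-ol
Product: 5 (3R)-tetradec-1-en-3-ol, via (2R)-2-undecyloxirane 4 (not isolated)
Conditions: n-BuLi (1 equiv), THF, −78 °C to rt; then Me3SI/n-BuLi (3 equiv each), THF, −10 °C to rt; then H2O
Reagents that add atoms: trimethylsulfonium iodide, C[S+](C)C.[I-]
Why: The lithium alkoxide closes to epoxide 4, dimethylsulfonium methylide (the Corey–Chaykovsky reagent) opens it at the CH2 terminus and further ylide triggers loss of Me2S from the betaine (one-carbon homologation of an epoxide to an allylic alcohol), all without touching the carbinol centre.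

**Step 3**
Reactants: 5 (3R)-tetradec-1-en-3-ol; 6 methyl 2-bromoprop-2-enoate
Product: 8 methyl (5R)-5-hydroxy-2-methylidenehexadecanoate, via bis(9-BBN) adduct 7 (not isolated)
Conditions: 9-BBN (2.2 equiv), THF, 0 °C to rt; then 6, PdCl2(dppf) (5 mol %), K3PO4 (3 M aq.), DMF, rt
Reagents that add atoms: none
Why: Anti-Markovnikov hydroboration of the vinyl group (the hydroxyl is held as its borinate) followed by B-alkyl Suzuki–Miyaura coupling with the activated vinyl bromide should join the terminal carbon to the acrylate α-carbon under a base mild enough to spare the ester.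

**Step 4**
Reactants: 8 methyl (5R)-5-hydroxy-2-methylidenehexadecanoate; 9 2-methylprop-2-enoyl chloride
Product: 10 methyl (5R)-2-methylidene-5-[(2-methylprop-2-enoyl)oxy]hexadecanoate
Conditions: Et3N, DMAP (cat.), CH2Cl2, 0 °C to rt
Reagents that add atoms: none
Why: DMAP-catalysed acylation puts the masked pyruvate on the secondary alcohol while the keto group of the other unit is still a methylidene, so no cyclic hemiketal can divert the hydroxyl.

**Step 5**
Reactants: 10 methyl (5R)-2-methylidene-5-[(2-methylprop-2-enoyl)oxy]hexadecanoate
Product: 11 methyl (5R)-2-oxo-5-[(2-oxopropanoyl)oxy]hexadecanoate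
Conditions: O3, CH2Cl2, −78 °C; then Me2S, −78 °C to rt
Reagents that add atoms: ozone, [O-][O+]=O
Why: Ozonolysis of both 1,1-disubstituted acrylate double bonds with reductive work-up should unveil the two α-keto esters in one operation without affecting the stereocentre.

**Step 6**
Reactants: 11 methyl (5R)-2-oxo-5-[(2-oxopropanoyl)oxy]hexadecanoate
Product: 13 2,5-dihydroxy-3-[(2R)-2-hydroxytridecyl]cyclohexa-2,5-diene-1,4-dione, via acyl-transfer triketone 12 (not isolated)
Conditions: KOtBu (3.5 equiv), THF (0.01 M, slow addition of 11), −40 °C to rt; then 1 M HCl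
Reagents that add atoms: none
Why: Mechanism: the enolate at C3 of the 2-oxo ester (future ring C3) adds to the pyruvate ester carbonyl (future C4) through a five-membered cyclic tetrahedral intermediate (5-exo-trig) that collapses with loss of the C2′ alkoxide, an O-to-C acyl transfer of the Baker–Venkataraman kind that forms C3–C4 and gives 12 as its enolate; the pyruvoyl methyl (future C6) is then enolised and attacks the methyl ester carbonyl (future C1) with loss of methoxide to form C6–C1. The only ring closed is the carbocycle, by a 6-(enolexo)-exo-trig Dieckmann condensation, and the cyclohexane-1,2,4,5-tetraone formed is the keto tautomer of the dihydroxyquinone, held as its dianion until the acid quench. The closest known reaction is the base-mediated double Claisen self-condensation of alkylpyruvic esters to 3,6-dialkyl-2,5-dihydroxy-1,4-benzoquinones, here run as a crossed and fully intramolecular variant. No stereocentre is formed, and the C2′ oxygen is two carbons away from the C3 carbanion, so β-elimination is not possible and the configuration should be retained. The step needs cross- over self-condensation and C-acylation over aldol addition: the tether gives only the C3 enolate a five-membered path to an ester carbonyl, the pyruvoyl methyl can reach the other unit before the transfer only through eight- or nine-membered rings, and in 12 the C2 ketone is tied up in the enolate so that the methyl enolate is left with the ester carbon alone. Aldol adducts of the pyruvate ketone are reversible under KOtBu, high dilution holds back intermolecular condensation, and the doubly deprotonated quinone is the thermodynamic sink.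

**Step 7**
Reactants: 13 2,5-dihydroxy-3-[(2R)-2-hydroxytridecyl]cyclohexa-2,5-diene-1,4-dione
Product: 14 2-hydroxy-3-[(2R)-2-hydroxytridecyl]-5-methoxycyclohexa-2,5-diene-1,4-dione
Conditions: MeOH, H2SO4 (cat.), rt
Reagents that add atoms: methanol, CO
Why: Acid-catalysed etherification of a hydroxyquinone (a vinylogous Fischer esterification) should occur only at the vinylogous acid spanning C1–C6–C5, because the one spanning C2–C3–C4 is shielded by the C3 side chain, a steric effect well known for 3-alkyl-2-hydroxyquinones.

**Step 8**
Reactants: 14 2-hydroxy-3-[(2R)-2-hydroxytridecyl]-5-methoxycyclohexa-2,5-diene-1,4-dione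
Product: 16 (2R)-1-(2-hydroxy-5-methoxy-3,6-dioxocyclohexa-1,4-dien-1-yl)tridecan-2-yl acetate, via quinone diacetate 15 (not isolated)
Conditions: Ac2O, pyridine, DMAP (cat.), 0 °C to rt; then H2O, rt
Reagents that add atoms: acetic anhydride, CC(=O)OC(C)=O
Why: Acetylation esterifies the secondary alcohol and also the acidic 2-hydroxyl, but the quinone acetate is a vinylogous mixed anhydride that aqueous pyridine should cleave selectively, leaving the alkyl acetate and the methyl ether.

**Compound list**
1 | (R)-epichlorohydrin, (2R)-2-(chloromethyl)oxirane | ClC[C@H]1CO1 | starting material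
2 | decylmagnesium bromide | CCCCCCCCCC[Mg]Br | starting material
3 | (2R)-1-chlorotridecan-2-ol | CCCCCCCCCCC[C@H](CCl)O | intermediate
4 | (2R)-2-undecyloxirane | CCCCCCCCCCC[C@@H]1CO1 | intermediate
5 | (3R)-tetradec-1-en-3-ol | CCCCCCCCCCC[C@H](C=C)O | intermediate
6 | methyl 2-bromoprop-2-enoate | COC(=O)C(Br)=C | starting material
7 | 9-{[(3S)-1-(9-borabicyclo[3.3.1]nonan-9-yl)tetradecan-3-yl]oxy}-9-borabicyclo[3.3.1]nonane (bis(9-BBN) adduct; same spatial arrangement as 5) | CCCCCCCCCCC[C@H](CCB1C2CCCC1CCC2)OB1C2CCCC1CCC2 | intermediate
8 | methyl (5R)-5-hydroxy-2-methylidenehexadecanoate | CCCCCCCCCCC[C@H](CCC(=C)C(=O)OC)O | intermediate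
9 | 2-methylprop-2-enoyl chloride (methacryloyl chloride) | CC(=C)C(=O)Cl | starting material
10 | methyl (5R)-2-methylidene-5-[(2-methylprop-2-enoyl)oxy]hexadecanoate | CCCCCCCCCCC[C@H](CCC(=C)C(=O)OC)OC(=O)C(C)=C | intermediate
11 | methyl (5R)-2-oxo-5-[(2-oxopropanoyl)oxy]hexadecanoate | CCCCCCCCCCC[C@H](CCC(=O)C(=O)OC)OC(=O)C(C)=O | intermediate
12 | methyl (3Z,5R)-5-hydroxy-3-(1-hydroxy-2-oxopropylidene)-2-oxohexadecanoate (enol form of the C-acylated triketone, present as its potassium enolate) | CCCCCCCCCCC[C@H](C/C(C(=O)C(=O)OC)=C(/O)C(C)=O)O | intermediate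
13 | 2,5-dihydroxy-3-[(2R)-2-hydroxytridecyl]cyclohexa-2,5-diene-1,4-dione | CCCCCCCCCCC[C@H](CC1=C(O)C(=O)C=C(O)C1=O)O | intermediate
14 | 2-hydroxy-3-[(2R)-2-hydroxytridecyl]-5-methoxycyclohexa-2,5-diene-1,4-dione | CCCCCCCCCCC[C@H](CC1=C(O)C(=O)C=C(OC)C1=O)O | intermediate
15 | (2R)-1-[2-(acetyloxy)-5-methoxy-3,6-dioxocyclohexa-1,4-dien-1-yl]tridecan-2-yl acetate | CCCCCCCCCCC[C@H](CC1=C(OC(C)=O)C(=O)C=C(OC)C1=O)OC(C)=O | intermediate
16 | (2R)-1-(2-hydroxy-5-methoxy-3,6-dioxocyclohexa-1,4-dien-1-yl)tridecan-2-yl acetate | CCCCCCCCCCC[C@H](CC1=C(O)C(=O)C=C(OC)C1=O)OC(C)=O | target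

**Step count and risks**
Total steps: 8. Longest linear sequence: 8 steps (1 to 16).

Steps most likely to fail:

Step 6. The pyruvate ketone may undergo aldol addition and condensation, the material may oligomerise, or the base may cleave the pyruvate ester before the acyl transfer, so that the ring does not close. The fallback is a classical aryl route without any condensation and sets out from 3. NaOH closes 3 to the epoxide 4, which is now isolated. 1,2,4,5-Tetramethoxybenzene is lithiated (n-BuLi, TMEDA, THF, 0 °C) and added to 4 with BF3·OEt2 at −78 °C to give (2R)-1-(2,3,5,6-tetramethoxyphenyl)tridecan-2-ol F1. Oxidative demethylation with (NH4)2Ce(NO3)6 in MeCN/H2O gives 3-[(2R)-2-hydroxytridecyl]-2,5-dimethoxycyclohexa-2,5-diene-1,4-dione F2. Aqueous NaOH followed by HCl cleaves both vinylogous esters, and the fallback comes back to the route at 13.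

Step 3. The bromoacrylate may polymerise or take up nucleophiles under the basic coupling conditions, the alkylborane may transmetalate slowly and protodeboronate, and the δ-hydroxy ester may lactonise. The fallback forms the same C–C bond by a radical reaction and sets out from 3. Finkelstein exchange (NaI, butan-2-one, reflux) gives (2R)-1-iodotridecan-2-ol F3. Keck-type radical allylation of F3 with methyl 2-[(tributylstannyl)methyl]prop-2-enoate (AIBN, benzene, 80 °C) tolerates the free hydroxyl, and the fallback comes back to the route at 8.

Step 7. The side-chain hydroxyl may attack the protonated vinylogous acid next to it (cyclodehydration to a dihydrofuran-fused quinone), and etherification may be slow or go too far. The fallback blocks the alcohol first and methylates by O-alkylation; it sets out from 13. Ac2O/pyridine/DMAP gives (2R)-1-[2,5-bis(acetyloxy)-3,6-dioxocyclohexa-1,4-dien-1-yl]tridecan-2-yl acetate F4. Water cleaves the two quinone acetates of F4 to give (2R)-1-(2,5-dihydroxy-3,6-dioxocyclohexa-1,4-dien-1-yl)tridecan-2-yl acetate F5. Me3SiCHN2 (1 equiv, toluene/MeOH, 0 °C) should methylate the more acidic, unhindered vinylogous acid of F5, and the fallback comes back to the route at 16.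

**Further compounds**
F1 | step 6 | (2R)-1-(2,3,5,6-tetramethoxyphenyl)tridecan-2-ol | CCCCCCCCCCC[C@H](Cc1c(OC)c(OC)cc(OC)c1OC)O
F2 | step 6 | 3-[(2R)-2-hydroxytridecyl]-2,5-dimethoxycyclohexa-2,5-diene-1,4-dione | CCCCCCCCCCC[C@H](CC1=C(OC)C(=O)C=C(OC)C1=O)O
F3 | step 3 | (2R)-1-iodotridecan-2-ol | CCCCCCCCCCC[C@H](CI)O
F4 | step 7 | (2R)-1-[2,5-bis(acetyloxy)-3,6-dioxocyclohexa-1,4-dien-1-yl]tridecan-2-yl acetate | CCCCCCCCCCC[C@H](CC1=C(OC(C)=O)C(=O)C=C(OC(C)=O)C1=O)OC(C)=O
F5 | step 7 | (2R)-1-(2,5-dihydroxy-3,6-dioxocyclohexa-1,4-dien-1-yl)tridecan-2-yl acetate | CCCCCCCCCCC[C@H](CC1=C(O)C(=O)C=C(O)C1=O)OC(C)=O
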